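**Retrosynthetic overview**

1. The last step removes five allyl groups (three aryl ethers, two esters) from the fully assembled, protected target 19.
2. The strategy rests on the O1–C2 aryl ether bond of the 1,4-benzodioxane: C2 is α to the carboxyl (an ideal invertive SN2 site), and the ring A catechol has two phenols of different acidity. The dioxane is the only ring formed and is closed last, on the complete skeleton, by an invertive intramolecular Mitsunobu etherification of threo hydroxy ester 17 (cis ring from inversion at C2).
3. Precursor 17 comes from a Knoevenagel–Doebner union (acrylate C=C) of aldehyde 16 with the lactate malonate half-ester 8.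
4. Aldehyde 16 carries the C3–O4 bond, made by invertive opening of cis-glycidate 15 (Jacobsen epoxidation of Z-cinnamate 14) with the more acidic 4-OH of 3,4-dihydroxybenzaldehyde.
5. Half-ester 8 takes its (R)-lactate centre from methyl (R)-glycidate, opened at C3 by an aryl Grignard reagent under CuI catalysis.

Key step: step 11

Remark: ring A is the benzo ring of the benzodioxane (the caffeoyl catechol); O4 is its oxygen para to the acrylate and O1 the one meta to it. Phosphonate 13 is taken not to be purchasable and is made in step 6.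

**Route**

Step 1
Reactants: 1 4-bromo-2-methoxyphenol
Product: 2 1-(allyloxy)-4-bromo-2-methoxybenzene
Conditions: allyl bromide, K2CO3, DMF, rt
Reagents that add atoms: allyl bromide, C=CCBr
Why: Williamson etherification of the phenoxide installs the allyl ether that the final palladium step removes.

Step 2
Reactants: 2 1-(allyloxy)-4-bromo-2-methoxybenzene; 3 methyl (R)-glycidate
Product: 5 methyl (2R)-3-(4-allyloxy-3-methoxyphenyl)-2-hydroxypropanoate, via arylmagnesium bromide 4 (not isolated)
Conditions: Mg, THF, reflux; then CuI (10 mol%), 3, THF, −40 to −20 °C; aq NH4Cl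
Reagents that add atoms: none
Why: Copper-catalysed opening of the glycidic ester by the aryl Grignard reagent occurs at the unsubstituted C3 (SN2), so the stereocentre of 3 is carried over untouched as the (R)-carbinol of the lactate.

Step 3
Reactants: 5 methyl (2R)-3-(4-allyloxy-3-methoxyphenyl)-2-hydroxypropanoate
Product: 6 allyl (2R)-3-(4-allyloxy-3-methoxyphenyl)-2-hydroxypropanoate
Conditions: allyl alcohol (solvent), Ti(OiPr)4 (10 mol%), 80 °C
Reagents that add atoms: allyl alcohol, C=CCO
Why: Titanate-catalysed transesterification in excess allyl alcohol is neutral and should leave the α-hydroxy stereocentre untouched.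

Step 4
Reactants: 6 allyl (2R)-3-(4-allyloxy-3-methoxyphenyl)-2-hydroxypropanoate; 7 Meldrum's acid
Product: 8 3-{[(2R)-1-(allyloxy)-3-(4-allyloxy-3-methoxyphenyl)-1-oxopropan-2-yl]oxy}-3-oxopropanoic acid (malonate half-ester)
Conditions: toluene, 100 °C
Reagents that add atoms: none
Why: Thermal acylation of the alcohol by Meldrum's acid (ring opening with loss of acetone) gives the malonic half-ester without base or coupling reagent, so the stereocentre is not endangered.

Step 5
Reactants: 9 3,4-dihydroxybenzaldehyde
Product: 10 3,4-bis(allyloxy)benzaldehyde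
Conditions: allyl bromide (2.5 equiv), K2CO3, DMF, 60 °C
Reagents that add atoms: allyl bromide, C=CCBr
Why: Double Williamson etherification protects both catechol oxygens as allyl ethers.

Step 6
Reactants: 11 diphenyl phosphite; 12 allyl bromoacetate
Product: 13 allyl 2-(diphenoxyphosphoryl)acetate
Conditions: Et3N, CH2Cl2, 0 °C to rt
Reagents that add atoms: none
Why: Amine-mediated Michaelis–Becker P-alkylation of the H-phosphonate by the α-bromo ester is the standard entry to diaryl phosphonoacetates.

Step 7
Reactants: 10 3,4-bis(allyloxy)benzaldehyde; 13 allyl 2-(diphenoxyphosphoryl)acetate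
Product: 14 allyl (Z)-3-[3,4-bis(allyloxy)phenyl]prop-2-enoate
Conditions: NaH, THF, −78 to −20 °C
Reagents that add atoms: none
Why: Ando-type Horner–Wadsworth–Emmons olefination, in which the electron-poor diaryl phosphonate makes oxaphosphetane collapse fast and kinetically controlled, should give mainly the Z-enoate, the E isomer being removed by chromatography.

Step 8
Reactants: 14 allyl (Z)-3-[3,4-bis(allyloxy)phenyl]prop-2-enoate
Product: 15 allyl (2R,3R)-3-[3,4-bis(allyloxy)phenyl]oxirane-2-carboxylate (cis-glycidate)
Conditions: chloro[(R,R)-N,N'-bis(3,5-di-tert-butylsalicylidene)-1,2-cyclohexanediaminato]manganese (5 mol%), 4-phenylpyridine N-oxide (25 mol%), aq NaOCl (pH 11.3, Na2HPO4), CH2Cl2, 0–4 °C; Et3N-deactivated silica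
Reagents that add atoms: sodium hypochlorite, [Na+].[O-]Cl
Why: In this Jacobsen–Katsuki epoxidation the oxo-manganese salen species oxidises the conjugated cis-disubstituted alkene much faster than the isolated terminal allyl double bonds, and the (R,R) ligand should direct oxygen to the face that gives the (2R,3R)-cis-glycidate, the N-oxide additive limiting leakage to the trans epoxide.

Step 9
Reactants: 15 allyl (2R,3R)-3-[3,4-bis(allyloxy)phenyl]oxirane-2-carboxylate; 9 3,4-dihydroxybenzaldehyde
Product: 16 allyl (2R,3S)-3-[3,4-bis(allyloxy)phenyl]-3-(4-formyl-2-hydroxyphenoxy)-2-hydroxypropanoate (threo)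
Conditions: Cs2CO3 (30 mol%), DMF, 50 °C, argon; aldehyde in excess, surplus removed on silica before step 10
Reagents that add atoms: none
Why: In this base-catalysed SN2 epoxide opening, a pure addition in which the C2 alkoxide passes its charge back to fresh phenol, only the 4-OH of 9 (para to the formyl group and by far the more acidic) is ionised, and it should attack the benzylic C3 with inversion (3R to 3S) while C2 keeps its configuration, which leaves the 3-OH free for the key step; the surplus of 9 keeps the base off the less acidic phenol of 16 and so guards against a second alkylation.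

Step 10
Reactants: 16 allyl (2R,3S)-3-[3,4-bis(allyloxy)phenyl]-3-(4-formyl-2-hydroxyphenoxy)-2-hydroxypropanoate; 8 malonate half-ester
Product: 17 allyl (2R,3S)-3-[3,4-bis(allyloxy)phenyl]-2-hydroxy-3-{2-hydroxy-4-[(E)-3-{[(2R)-1-(allyloxy)-3-(4-allyloxy-3-methoxyphenyl)-1-oxopropan-2-yl]oxy}-3-oxoprop-1-enyl]phenoxy}propanoate (threo precursor)
Conditions: pyridine, piperidine (20 mol%), 60 °C; half-ester in moderate excess
Reagents that add atoms: none
Why: Knoevenagel–Doebner condensation of the malonic half-ester with the aldehyde, followed by decarboxylation, should give the (E)-cinnamate ester directly under conditions too mild to touch the allyl esters, the α-hydroxy ester or the stereocentres.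

Step 11
Reactants: 17 threo hydroxy ester with free ring A 3-OH
Product: 19 allyl (2S,3S)-3-[3,4-bis(allyloxy)phenyl]-7-[(E)-3-{[(2R)-1-(allyloxy)-3-(4-allyloxy-3-methoxyphenyl)-1-oxopropan-2-yl]oxy}-3-oxoprop-1-enyl]-2,3-dihydro-1,4-benzodioxine-2-carboxylate (cis; penta-allyl-protected target), via alkoxyphosphonium phenoxide 18 (not isolated)
Conditions: PPh3, DIAD, THF (0.01 M), 0 °C to rt
Reagents that add atoms: none
Why: PPh3 and DIAD form the betaine, which deprotonates the only acidic group of 17 (the ring A phenol meta to the acrylate) and turns the C2 hydroxyl into an alkoxyphosphonium leaving group (18), after which the phenoxide oxygen O1 displaces triphenylphosphine oxide from C2 from the rear. The closest known reaction type is the Mitsunobu etherification of α-hydroxy esters with phenols, used intramolecularly for 2,3-disubstituted 1,4-benzodioxanes. The dioxane ring is closed in the 6-exo-tet mode, the leaving group lying outside the forming ring. The new stereocentre C2 is controlled by SN2 inversion of the (2R)-carbinol set in step 8, giving (2S), while C3 (S, set in step 9) is not touched, so the threo precursor can only give the cis ring. The step needs substitution to win over ionisation and elimination, which the adjacent ester carbonyl should secure because it disfavours a cation at C2 and accelerates SN2, and it needs the correct oxygen to attack, which is secured because O4 was used in step 9 and O1 is the single free phenol. High dilution is proposed to suppress intermolecular etherification.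

Step 12
Reactants: 19 penta-allyl-protected cis-benzodioxane
Product: 20 (2S,3S)-7-[(E)-3-{[(1R)-1-carboxy-2-(4-hydroxy-3-methoxyphenyl)ethyl]oxy}-3-oxoprop-1-enyl]-3-(3,4-dihydroxyphenyl)-2,3-dihydro-1,4-benzodioxine-2-carboxylic acid (CNP0249420.1)
Conditions: Pd(PPh3)4 (10 mol%), morpholine (15 equiv), degassed THF, rt; dilute aq citric acid work-up
Reagents that add atoms: none
Why: In this Tsuji–Trost deallylation zerovalent palladium ionises each allyl ester and allyl aryl ether to a π-allyl complex that morpholine intercepts, near-neutral conditions that should spare the cinnamate ester, its alkene and the epimerisable cis C2 centre.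

**Compound list**

1 | 4-bromo-2-methoxyphenol | COc1cc(Br)ccc1O | starting material
2 | 1-(allyloxy)-4-bromo-2-methoxybenzene | COc1cc(Br)ccc1OCC=C | intermediate
3 | methyl (R)-glycidate | COC(=O)[C@H]1CO1 | starting material
4 | (4-allyloxy-3-methoxyphenyl)magnesium bromide | COc1cc([Mg]Br)ccc1OCC=C | intermediate
5 | methyl (2R)-3-(4-allyloxy-3-methoxyphenyl)-2-hydroxypropanoate | COC(=O)[C@H](O)Cc1ccc(OCC=C)c(OC)c1 | intermediate
6 | allyl (2R)-3-(4-allyloxy-3-methoxyphenyl)-2-hydroxypropanoate | C=CCOC(=O)[C@H](O)Cc1ccc(OCC=C)c(OC)c1 | intermediate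
7 | Meldrum's acid | CC1(C)OC(=O)CC(=O)O1 | starting material
8 | 3-{[(2R)-1-(allyloxy)-3-(4-allyloxy-3-methoxyphenyl)-1-oxopropan-2-yl]oxy}-3-oxopropanoic acid | OC(=O)CC(=O)O[C@H](Cc1ccc(OCC=C)c(OC)c1)C(=O)OCC=C | intermediate
9 | 3,4-dihydroxybenzaldehyde | O=Cc1ccc(O)c(O)c1 | starting material
10 | 3,4-bis(allyloxy)benzaldehyde | O=Cc1ccc(OCC=C)c(OCC=C)c1 | intermediate
11 | diphenyl phosphite | O=[PH](Oc1ccccc1)Oc1ccccc1 | starting material
12 | allyl bromoacetate | C=CCOC(=O)CBr | starting material
13 | allyl 2-(diphenoxyphosphoryl)acetate | C=CCOC(=O)CP(=O)(Oc1ccccc1)Oc1ccccc1 | intermediate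
14 | allyl (Z)-3-[3,4-bis(allyloxy)phenyl]prop-2-enoate | C=CCOC(=O)/C=C\c1ccc(OCC=C)c(OCC=C)c1 | intermediate
15 | allyl (2R,3R)-3-[3,4-bis(allyloxy)phenyl]oxirane-2-carboxylate (cis) | C=CCOC(=O)[C@@H]1O[C@@H]1c1ccc(OCC=C)c(OCC=C)c1 | intermediate
16 | allyl (2R,3S)-3-[3,4-bis(allyloxy)phenyl]-3-(4-formyl-2-hydroxyphenoxy)-2-hydroxypropanoate | O=Cc1ccc(O[C@@H](c2ccc(OCC=C)c(OCC=C)c2)[C@@H](O)C(=O)OCC=C)c(O)c1 | intermediate
17 | threo (2R,3S) hydroxy ester on O4 of the allyl-protected caffeoyl (R)-lactate, free 3-OH | COc1cc(C[C@@H](OC(=O)/C=C/c2ccc(O[C@@H](c3ccc(OCC=C)c(OCC=C)c3)[C@@H](O)C(=O)OCC=C)c(O)c2)C(=O)OCC=C)ccc1OCC=C | intermediate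
18 | C2 alkoxytriphenylphosphonium, ring A phenoxide zwitterion of 17 | COc1cc(C[C@@H](OC(=O)/C=C/c2ccc(O[C@@H](c3ccc(OCC=C)c(OCC=C)c3)[C@@H](O[P+](c3ccccc3)(c3ccccc3)c3ccccc3)C(=O)OCC=C)c([O-])c2)C(=O)OCC=C)ccc1OCC=C | intermediate
19 | penta-allyl-protected target, cis (2S,3S) dioxane | COc1cc(C[C@@H](OC(=O)/C=C/c2ccc3c(c2)O[C@H](C(=O)OCC=C)[C@H](c2ccc(OCC=C)c(OCC=C)c2)O3)C(=O)OCC=C)ccc1OCC=C | intermediate
20 | CNP0249420.1 | COc1cc(C[C@@H](OC(=O)/C=C/c2ccc3c(c2)O[C@H](C(=O)O)[C@H](c2ccc(O)c(O)c2)O3)C(=O)O)ccc1O | target

**Step count and risks**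

Total step count: 12. Longest linear sequence: 7 steps (1, 2, 3, 4, 10, 11, 12; the branch 5, 7, 8, 9, 10, 11, 12 is equally long).

Steps most likely to fail:

1. Step 11 (key step). The activated C2 oxygen may be lost by β-elimination toward the 3-aryloxycinnamate. The electron-rich C3 aryl group may also participate (1,2-aryl shift through a phenonium ion) and erode the inversion, or slow closure at the hindered carbinol may let the hydrazide be alkylated. Fallback: stepwise activation and displacement in place of the redox condensation, setting out from 17 and returning at 19. The ring A phenol of 17 is silylated selectively (TBSCl, imidazole, DMF, 0 °C; phenols react faster than the hindered α-hydroxy ester) to give the aryl silyl ether F4. The C2 hydroxyl is then mesylated (MsCl, Et3N, CH2Cl2, 0 °C) to give the mesylate F5. CsF in DMF at rt unmasks the phenoxide, which should displace the α-mesyloxy ester in a 6-exo-tet SN2 reaction with inversion to give 19.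

2. Step 8. Rotation in the radical intermediate, which the electron-rich aryl ring stabilises, may divert the cis alkene to the trans epoxide; enantioselection may be incomplete; and the acid-sensitive epoxide may be lost on isolation. Fallback: an auxiliary-controlled aldol (Darzens-type) sequence, setting out from 10 and returning at 15. The boron enolate of (S)-4-benzyl-3-(chloroacetyl)oxazolidin-2-one (Bu2BOTf, iPr2NEt, CH2Cl2, −78 to 0 °C) should add to 10 in the Evans syn sense to give the syn chlorohydrin imide F1. Bromomagnesium allyloxide (allyl alcohol, MeMgBr, THF, 0 °C) exchanges the auxiliary for the allyl ester to give the chlorohydrin ester F2. K2CO3 in DMF closes F2 by displacement of chloride with inversion at C2 to give cis-glycidate 15.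

3. Step 9. The formyl-stabilised phenoxide is a weak nucleophile, and forcing conditions may let the electron-rich benzylic C–O bond ionise, eroding the inversion at C3. Fallback: reverse the order of fragment union, setting out from 8, 9 and 15 and returning at 17. Knoevenagel–Doebner condensation of 8 with 9 (pyridine, piperidine, 60 °C) gives the caffeoyl lactate with free catechol F3. Its more nucleophilic 4-phenoxide (para to the acrylate and still the more acidic oxygen) opens 15 at C3 with inversion (Cs2CO3, DMF, 40 °C) to give 17 directly.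

Further compounds
F1 | step 8 | (4S)-4-benzyl-3-{(2S,3R)-3-[3,4-bis(allyloxy)phenyl]-2-chloro-3-hydroxypropanoyl}oxazolidin-2-one | O=C1OC[C@H](Cc2ccccc2)N1C(=O)[C@@H](Cl)[C@H](O)c1ccc(OCC=C)c(OCC=C)c1
F2 | step 8 | allyl (2S,3R)-3-[3,4-bis(allyloxy)phenyl]-2-chloro-3-hydroxypropanoate | C=CCOC(=O)[C@@H](Cl)[C@H](O)c1ccc(OCC=C)c(OCC=C)c1
F3 | step 9 | allyl (2R)-3-(4-allyloxy-3-methoxyphenyl)-2-{[(E)-3-(3,4-dihydroxyphenyl)prop-2-enoyl]oxy}propanoate | COc1cc(C[C@@H](OC(=O)/C=C/c2ccc(O)c(O)c2)C(=O)OCC=C)ccc1OCC=C
F4 | step 11 | ring A 3-O-tert-butyldimethylsilyl ether of 17 | COc1cc(C[C@@H](OC(=O)/C=C/c2ccc(O[C@@H](c3ccc(OCC=C)c(OCC=C)c3)[C@@H](O)C(=O)OCC=C)c(O[Si](C)(C)C(C)(C)C)c2)C(=O)OCC=C)ccc1OCC=C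
F5 | step 11 | C2 methanesulfonate of F4 | COc1cc(C[C@@H](OC(=O)/C=C/c2ccc(O[C@@H](c3ccc(OCC=C)c(OCC=C)c3)[C@@H](OS(C)(=O)=O)C(=O)OCC=C)c(O[Si](C)(C)C(C)(C)C)c2)C(=O)OCC=C)ccc1OCC=C
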